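**Retrosynthetic overview**
1. Target 22 comes from lactone dialdehyde 17 by masking both CHO groups, correcting C11, reducing the lactone, acetylating O18 and unmasking.
2. The nine-membered carbocycle is the only ring formed. It closes in one event, C2 to C10, on the acyclic C20 chain 16. This is the polar equivalent of the 2,10-cyclisation of a geranylgeranyl chain.
3. Enedial 16 comes from singlet-oxygen unmasking of the acyclic furano-butenolide 14. Its butenolide carries O9 and C18 and is opened later.
4. Butenolide 14 comes from aldehyde 7 by D-proline α-aminoxylation (sets C9), Z-selective olefination with 10 and lactonisation.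
5. Aldehyde 7 comes from geranyl acetate (supplies the 6E alkene) and a 3-furylmethyl Grignard reagent.

Assumption: atom labels C1–C20 follow geranylgeraniol numbering, and the target is read as 2R,9S,10R,11S with 6E and with C3=C4 ring-cis (E by CIP). C1 and C20 are the CHO carbons, C9 carries OH, and C18 carries OAc.

**Step 1**
Reactants: 1 geranyl acetate
Product: 2 6,7-epoxygeranyl acetate (racemic epoxide)
Conditions: mCPBA (1.0 equiv), NaHCO3, CH2Cl2, 0 °C
Reagents that add atoms: mCPBA O=C(OO)c1cccc(Cl)c1
Why: Prilezhaev epoxidation takes the electron-rich 6,7-alkene because the 2,3-alkene is deactivated by the allylic acetate; the new centre is destroyed in step 4.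

**Step 2**
Reactants: 3 furan-3-ylmethanol
Product: 4 3-(chloromethyl)furan
Conditions: SOCl2, pyridine, Et2O, 0 °C; used at once
Reagents that add atoms: thionyl chloride O=S(Cl)Cl
Why: Chlorodehydroxylation through the chlorosulfite gives the labile furylmethyl chloride needed for Grignard formation.

**Step 3**
Reactants: 4 3-(chloromethyl)furan; 2 6,7-epoxygeranyl acetate
Product: 6 10,11-epoxydendrolasin, via (furan-3-ylmethyl)magnesium chloride 5 (not isolated)
Conditions: Mg, THF, 0 °C; then 2, Li2CuCl4 (5 mol%), THF, −20 → 0 °C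
Reagents that add atoms: none
Why: Copper-catalysed Grignard allylic substitution (Fouquet–Schlosser type) displaces the primary allylic acetate at its α-carbon with retention of the E-alkene, and the trisubstituted epoxide reacts far more slowly.

**Step 4**
Reactants: 6 10,11-epoxydendrolasin
Product: 7 (4E)-7-(furan-3-yl)-4-methylhept-4-enal
Conditions: H5IO6 (1.2 equiv), THF/Et2O, 0 °C, 45 min
Reagents that add atoms: none
Why: Periodic acid opens the epoxide at its tertiary carbon and cleaves the glycol (Malaprade cleavage), which releases the C10 aldehyde and acetone.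

**Step 5**
Reactants: 8 ethyl (diphenoxyphosphoryl)acetate; 9 5-bromo-2-methylpent-2-ene
Product: 10 ethyl 2-(diphenoxyphosphoryl)-6-methylhept-5-enoate (racemic)
Conditions: NaH, DMSO, rt → 50 °C
Reagents that add atoms: none
Why: SN2 alkylation of the stabilised phosphonate carbanion gives the α-homoprenyl Ando reagent.

**Step 6**
Reactants: 7 (4E)-7-(furan-3-yl)-4-methylhept-4-enal; 10 ethyl 2-(diphenoxyphosphoryl)-6-methylhept-5-enoate
Product: 12 ethyl (2Z,4S,6E)-9-(furan-3-yl)-6-methyl-2-(4-methylpent-3-enyl)-4-(phenylaminooxy)nona-2,6-dienoate, via (2S)-2-(phenylaminooxy) aldehyde 11 (not isolated)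
Conditions: PhNO (1.0 equiv), D-proline (20 mol%), MeCN, −20 °C, 24 h; then added to 10 (1.4 equiv)/NaH, THF, −78 → 0 °C
Reagents that add atoms: nitrosobenzene O=Nc1ccccc1
Why: Enamine-catalysed α-aminoxylation with D-proline sets C9 as S through the acid-directed O-selective attack on nitrosobenzene, and the Ando-type Z-selective Horner–Wadsworth–Emmons reaction places the ester cis to C9.

**Step 7**
Reactants: 12 ethyl (2Z,4S,6E)-aminoxy dienoate
Product: 14 (5S)-5-[(2E)-5-(furan-3-yl)-2-methylpent-2-enyl]-3-(4-methylpent-3-enyl)furan-2(5H)-one, via (Z)-γ-hydroxy ester 13 (not isolated)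
Conditions: Cu(OAc)2·H2O (30 mol%), EtOH, rt, 12 h
Reagents that add atoms: none
Why: Cu(II)-catalysed N–O cleavage frees the C9 alcohol, which lies cis to the ester and lactonises spontaneously without touching C9; any E-ester cannot lactonise and is removed by chromatography.

**Step 8**
Reactants: 14 (5S)-furano-butenolide
Product: 17 cis-fused cyclononadiene γ-lactone dialdehyde (C2 C9 C10 as in the target; C11 epimer mixture), via furan endoperoxide 15 (not isolated), via (Z)-enedial butenolide 16 (not isolated)
Conditions: O2, TPP (0.2 mol%), white LED, CH2Cl2, −78 °C, 15 min; Me2S (3 equiv), −78 → 0 °C; then syringe pump (8 h) into MgBr2·OEt2 (2 equiv), i-Pr2NEt (2.2 equiv), CH2Cl2 (final 1 mM), 0 °C → rt; pH 7 buffer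
Reagents that add atoms: dioxygen O=O
Why: Proposed new method: singlet oxygen adds [4+2] to the furan faster than it undergoes ene reactions with trisubstituted alkenes, and Me2S reduces the endoperoxide to the cis-enedial (both known); Mg(II) chelation of the cis-dialdehyde then lets Hünig's base remove a C4 proton, and the dienolate can bond to the butenolide β-carbon C10 only through its α-carbon C2, because bonding through C4 would need an E-cycloheptene, so this intramolecular Michael addition closes the nine-membered ring and leaves C3=C4 conjugated with C20HO and ring-cis; the short E-alkene tether reaches C10 only on the face syn to C8, which sets C10 from C9 with a cis ring fusion, and C1 and C11 must both point out of the forming ring, which puts H2 anti to H10 and sets C2; the closest known reaction types are base-induced cyclisations of furan-derived cis-enediones, dienamine Rauhut–Currier-type cyclisations of 8-oxogeranial-type dialdehydes to iridoids, and the Mg/amine-mediated dienolate Michael closure of nine-membered rings in nonadride dimerisations.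

**Step 9**
Reactants: 17 lactone dialdehyde
Product: 18 bis(dimethyl acetal) of 17
Conditions: HC(OMe)3 (10 equiv), MeOH, PPTS (10 mol%), rt
Reagents that add atoms: trimethyl orthoformate COC(OC)OC; methanol CO
Why: Acid-catalysed acetalisation masks both aldehydes and removes the acidity of C2–H, while the γ-lactone and alkenes are inert at room temperature.

**Step 10**
Reactants: 18 bis(dimethyl acetal) lactone
Product: 20 C9,C18-diol bis(dimethyl acetal), via C11-equilibrated lactone 19 (not isolated)
Conditions: t-BuOK (0.2 equiv), THF, 0 °C → rt, 1 h; then LiAlH4 (2 equiv), 0 °C; Rochelle work-up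
Reagents that add atoms: none
Why: Base-catalysed epimerisation through the lactone enolate moves the homoprenyl chain to the convex face, trans to the C10 substituent, and so sets C11 as in the target; retro-Michael is impossible because C2 is no longer stabilised, and LiAlH4 then reduces the lactone to the 1,4-diol.

**Step 11**
Reactants: 20 diol bis(dimethyl acetal)
Product: 21 C18 monoacetate bis(dimethyl acetal)
Conditions: Ac2O (1.1 equiv), pyridine, CH2Cl2, −20 → 0 °C
Reagents that add atoms: acetic anhydride CC(=O)OC(C)=O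
Why: Chemoselective acylation takes the primary C18 alcohol far faster than the hindered secondary ring alcohol at C9.

**Step 12**
Reactants: 21 monoacetate bis(dimethyl acetal)
Product: 22 target CNP0284729.1
Conditions: 10% aq. oxalic acid on SiO2, CH2Cl2, rt
Reagents that add atoms: water O
Why: Mild heterogeneous acetal hydrolysis (wet silica/oxalic acid) frees the allylic and the saturated aldehyde without cleaving the acetate or enolising C2.

**Compound list**
1 | geranyl acetate | CC(=O)OC/C=C(\C)CCC=C(C)C | starting material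
2 | 6,7-epoxygeranyl acetate (racemic epoxide) | CC(=O)OC/C=C(\C)CCC1OC1(C)C | intermediate
3 | furan-3-ylmethanol | OCc1ccoc1 | starting material
4 | 3-(chloromethyl)furan | ClCc1ccoc1 | intermediate
5 | (furan-3-ylmethyl)magnesium chloride | Cl[Mg]Cc1ccoc1 | intermediate
6 | 10,11-epoxydendrolasin, 3-[(3E)-6-(3,3-dimethyloxiran-2-yl)-4-methylhex-3-enyl]furan | CC1(C)OC1CC/C(C)=C/CCc1ccoc1 | intermediate
7 | (4E)-7-(furan-3-yl)-4-methylhept-4-enal | O=CCC/C(C)=C/CCc1ccoc1 | intermediate
8 | ethyl (diphenoxyphosphoryl)acetate | CCOC(=O)CP(=O)(Oc1ccccc1)Oc1ccccc1 | starting material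
9 | 5-bromo-2-methylpent-2-ene | CC(C)=CCCBr | starting material
10 | ethyl 2-(diphenoxyphosphoryl)-6-methylhept-5-enoate (racemic) | CCOC(=O)C(CCC=C(C)C)P(=O)(Oc1ccccc1)Oc1ccccc1 | intermediate
11 | (2S,4E)-7-(furan-3-yl)-4-methyl-2-(phenylaminooxy)hept-4-enal | O=C[C@@H](ONc1ccccc1)C/C(C)=C/CCc1ccoc1 | intermediate
12 | ethyl (2Z,4S,6E)-9-(furan-3-yl)-6-methyl-2-(4-methylpent-3-enyl)-4-(phenylaminooxy)nona-2,6-dienoate | CCOC(=O)/C(CCC=C(C)C)=C\[C@@H](ONc1ccccc1)C/C(C)=C/CCc1ccoc1 | intermediate
13 | ethyl (2Z,4S,6E)-9-(furan-3-yl)-4-hydroxy-6-methyl-2-(4-methylpent-3-enyl)nona-2,6-dienoate | CCOC(=O)/C(CCC=C(C)C)=C\[C@@H](O)C/C(C)=C/CCc1ccoc1 | intermediate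
14 | (5S)-5-[(2E)-5-(furan-3-yl)-2-methylpent-2-enyl]-3-(4-methylpent-3-enyl)furan-2(5H)-one | O=C1O[C@@H](C/C(C)=C/CCc2ccoc2)C=C1CCC=C(C)C | intermediate
15 | furan endoperoxide of 14 (2,3,7-trioxabicyclo[2.2.1]hept-5-ene, bridgeheads unassigned) | O=C1O[C@@H](C/C(C)=C/CCC2=CC3OOC2O3)C=C1CCC=C(C)C | intermediate
16 | (2Z)-2-{(3E)-4-methyl-5-[(2S)-4-(4-methylpent-3-enyl)-5-oxo-2,5-dihydrofuran-2-yl]pent-3-enyl}but-2-enedial | O=C1O[C@@H](C/C(C)=C/CC/C(C=O)=C/C=O)C=C1CCC=C(C)C | intermediate
17 | nine-membered ring C2–C10 with ring-cis 3-en-20-al, 6E alkene and C1 formyl; γ-lactone C18(=O)–O9 cis-fused at C9–C10; H2 anti to H10; C11 epimer mixture | O=C1O[C@H]2C/C(C)=C/C/C=C(/C=O)[C@H](C=O)[C@H]2C1CCC=C(C)C | intermediate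
18 | bis(dimethyl acetal) of 17 (C11 epimer mixture) | O=C1O[C@H]2C/C(C)=C/C/C=C(/C(OC)OC)[C@H](C(OC)OC)[C@H]2C1CCC=C(C)C | intermediate
19 | C11-equilibrated lactone, homoprenyl trans to the C10 ring substituent | O=C1O[C@H]2C/C(C)=C/C/C=C(/C(OC)OC)[C@H](C(OC)OC)[C@H]2[C@@H]1CCC=C(C)C | intermediate
20 | C9,C18-diol bis(dimethyl acetal), all four centres as in the target | OC[C@@H](CCC=C(C)C)[C@H]1[C@@H](O)C/C(C)=C/C/C=C(/C(OC)OC)[C@@H]1C(OC)OC | intermediate
21 | C18 monoacetate bis(dimethyl acetal) | CC(=O)OC[C@@H](CCC=C(C)C)[C@H]1[C@@H](O)C/C(C)=C/C/C=C(/C(OC)OC)[C@@H]1C(OC)OC | intermediate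
22 | CNP0284729.1 (2R,9S,10R,11S) | CC(=O)OC[C@@H](CCC=C(C)C)[C@H]1[C@@H](O)C/C(C)=C/C/C=C(/C=O)[C@@H]1C=O | target

**Totals**
Total step count: 12.
Longest linear sequence: 10 steps (1, 3, 4, 6, 7, 8, 9, 10, 11, 12) from geranyl acetate.

**Steps most likely to fail**

Step 8 is the weakest. It asks a delocalised dienolate to close a strained nine-membered ring on a poorly electrophilic α-alkylbutenolide. Any γ-deprotonation of the butenolide would erode C9, and some ene oxidation of the side-chain alkenes is possible. The fallback sets out from 14 and comes back at 17. Enedial 16 is generated as before and trapped at −78 °C with TBSOTf (1.05 equiv)/Et3N as the tert-butyldimethylsilyl dienol ether F1. This is purified and closed without any base by silylium catalysis (Tf2NH 5 mol%, CH2Cl2, 1 mM, −40 °C). The closure is an intramolecular Mukaiyama–Michael addition that gives the cyclised silyl ketene acetal F2, and buffered aqueous work-up hydrolyses F2 to 17.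

Step 12 is second. C2–H is α to a formyl group and allylic, so acid can epimerise it or move the double bond, and the free C9 hydroxyl can capture the C1 oxocarbenium ion. The fallback sets out from 17 and comes back at 22, and it replaces acid-labile masks by masks removed at neutral pH. Me2NNH2/MgSO4 converts 17 into the bis(N,N-dimethylhydrazone) lactone F3. Catalytic t-BuOK gives the C11-equilibrated bis(hydrazone) lactone F4, which LiAlH4 reduces in the same flask to the bis(hydrazone) diol F5. Ac2O/pyridine gives the bis(hydrazone) C18 monoacetate F6. Finally CuCl2 in THF/pH 7 phosphate buffer releases both aldehydes as 22.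

Step 4 is third. The acidic oxidant can trigger the known furan-terminated cationic cyclisation of the epoxy-polyene, or degrade the furan. The fallback sets out from 2 and comes back at 7, and it cleaves the epoxide before the furan is present. H5IO6 converts 2 into (E)-6-acetoxy-4-methylhex-4-enal F7. HC(OMe)3/MeOH/PPTS gives its dimethyl acetal F8. Li2CuCl4-catalysed coupling with Grignard reagent 5 gives the furyl dimethyl acetal F9, and wet silica/oxalic acid releases 7.

**Further compounds**
F1 | step 8 | tert-butyldimethylsilyl dienol ether of 16 (1E; C5 cis to C2 at C3=C4) | O=C1O[C@@H](C/C(C)=C/C/C=C(/C=O)\C=C\O[Si](C)(C)C(C)(C)C)C=C1CCC=C(C)C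
F2 | step 8 | cyclised silyl ketene acetal (2-silyloxy-4,5-dihydrofuran form of 17) | CC(C)=CCCC1=C(O[Si](C)(C)C(C)(C)C)O[C@H]2C/C(C)=C/C/C=C(/C=O)[C@H](C=O)[C@@H]12
F3 | step 12 | bis(N,N-dimethylhydrazone) lactone (C11 epimer mixture) | O=C1O[C@H]2C/C(C)=C/C/C=C(/C=NN(C)C)[C@H](C=NN(C)C)[C@H]2C1CCC=C(C)C
F4 | step 12 | C11-equilibrated bis(hydrazone) lactone | O=C1O[C@H]2C/C(C)=C/C/C=C(/C=NN(C)C)[C@H](C=NN(C)C)[C@H]2[C@@H]1CCC=C(C)C
F5 | step 12 | bis(hydrazone) diol | OC[C@@H](CCC=C(C)C)[C@H]1[C@@H](O)C/C(C)=C/C/C=C(/C=NN(C)C)[C@@H]1C=NN(C)C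
F6 | step 12 | bis(hydrazone) C18 monoacetate | CC(=O)OC[C@@H](CCC=C(C)C)[C@H]1[C@@H](O)C/C(C)=C/C/C=C(/C=NN(C)C)[C@@H]1C=NN(C)C
F7 | step 4 | (E)-6-acetoxy-4-methylhex-4-enal | CC(=O)OC/C=C(\C)CCC=O
F8 | step 4 | (E)-6,6-dimethoxy-3-methylhex-2-enyl acetate | CC(=O)OC/C=C(\C)CCC(OC)OC
F9 | step 4 | 3-[(3E)-7,7-dimethoxy-4-methylhept-3-enyl]furan | COC(OC)CC/C(C)=C/CCc1ccoc1
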